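**Retrosynthetic overview**
- The target comes from fluoride desilylation after a para-Claisen–Cope rearrangement of the 5-O-prenyl ether of a (2S)-5-hydroxy-7-methoxyflavan with TIPS-protected B-ring phenols; C8 is para to O5, so the prenyl group goes on last.
- The (2S)-flavan comes from Ir-catalysed asymmetric hydrogenation of the 2-aryl-4H-chromene, itself made by cyclodehydration of a 1-aryl-3-(2,6-dihydroxy-4-methoxyphenyl)propan-1-one (symmetric A ring, so no regiochemical question).
- Key C–C bond (C4–C4a): the ketone comes from a palladium homoenolate (d3 synthon, from a 1-arylcyclopropanol) and a 2,6-dialkoxy-4-methoxyaryl iodide; the β-carbon of a ketone and an aryl halide carbon are both normally electrophilic.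
- The cyclopropanol comes from a Kulinkovich reaction on silylated methyl 2,4-dihydroxybenzoate; the aryl iodide comes from MOM protection and directed ortho-lithiation/iodination of 5-methoxyresorcinol.
- Rings: both benzene rings are bought; a cyclopropane is made (step 2) and opened (step 5); the pyran ring is closed in step 6 and its only stereocentre is set in step 7.

Assumption: the stereocentre in the SMILES is read as (2S); methyl 2,4-dihydroxybenzoate and 5-methoxyresorcinol are taken as stock chemicals.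

**Route**

Step 1
Reactants: 1 methyl 2,4-dihydroxybenzoate
Product: 2 methyl 2,4-bis(triisopropylsilyloxy)benzoate
Conditions: TIPSOTf (2.4 equiv), 2,6-lutidine (3 equiv), CH2Cl2, 0 °C → rt
Reagents that add atoms: triisopropylsilyl trifluoromethanesulfonate, CC(C)[Si](C(C)C)(C(C)C)OS(=O)(=O)C(F)(F)F
Why: Phenol silylation with a silyl triflate, strong enough to cap the ester-chelated ortho phenol as well; aryl TIPS ethers tolerate Grignard reagents, Pd/carbonate, dilute acid and H2, and leave with fluoride at the end.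

Step 2
Reactants: 2 methyl 2,4-bis(triisopropylsilyloxy)benzoate
Product: 3 1-[2,4-bis(triisopropylsilyloxy)phenyl]cyclopropan-1-ol
Conditions: EtMgBr (3 equiv), Ti(OiPr)4 (30 mol%), THF, 0 °C → rt; aq. NH4Cl
Reagents that add atoms: ethylmagnesium bromide, CC[Mg]Br
Why: Kulinkovich reaction, in which the titanacyclopropane formed from EtMgBr and Ti(OiPr)4 acts as a 1,2-dicarbanion that adds twice to the ester carbonyl, giving the 1-arylcyclopropanol that serves as a latent ketone homoenolate.

Step 3
Reactants: 4 5-methoxybenzene-1,3-diol (5-methoxyresorcinol)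
Product: 5 1-methoxy-3,5-bis(methoxymethoxy)benzene
Conditions: NaH (2.4 equiv), MOMCl (2.4 equiv), DMF, 0 °C → rt
Reagents that add atoms: chloromethyl methyl ether, COCCl
Why: Williamson-type O-alkylation of both phenoxides; the MOM ethers are the directing groups for step 4, survive Pd/Cs2CO3 and are removed by acid in step 6.

Step 4
Reactants: 5 1-methoxy-3,5-bis(methoxymethoxy)benzene
Product: 7 2-iodo-5-methoxy-1,3-bis(methoxymethoxy)benzene, via aryllithium 6 (not isolated)
Conditions: n-BuLi (1.15 equiv), THF, 0 °C, 1 h; then I2 (1.2 equiv), −78 °C → rt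
Reagents that add atoms: n-butyllithium, CCCC[Li] (Li in 6 only); iodine, II
Why: Directed ortho-metalation, where the position flanked by two OMOM groups is the most acidic and doubly chelated so lithiation goes there rather than next to OMe, followed by iodinolysis of the aryllithium.

Step 5
Reactants: 3 1-[2,4-bis(triisopropylsilyloxy)phenyl]cyclopropan-1-ol (1.3 equiv); 7 2-iodo-5-methoxy-1,3-bis(methoxymethoxy)benzene
Product: 8 1-[2,4-bis(triisopropylsilyloxy)phenyl]-3-[4-methoxy-2,6-bis(methoxymethoxy)phenyl]propan-1-one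
Conditions: Pd(OAc)2 (10 mol%), XPhos (20 mol%), Cs2CO3 (2 equiv), toluene, 80 °C, Ar
Reagents that add atoms: none
Why: Pd-catalysed ring-opening cross-coupling of a cyclopropanol, in which the Ar–Pd(II) cyclopropanolate undergoes strain-driven β-carbon elimination to a β-palladated ketone (palladium homoenolate) that reductively eliminates onto the aryl group, the bulky biarylphosphine favouring oxidative addition into the hindered iodide and C–C reductive elimination over β-hydride loss.

Step 6
Reactants: 8 1-[2,4-bis(triisopropylsilyloxy)phenyl]-3-[4-methoxy-2,6-bis(methoxymethoxy)phenyl]propan-1-one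
Product: 11 2-[2,4-bis(triisopropylsilyloxy)phenyl]-7-methoxy-4H-chromen-5-ol, via diol ketone 9 (not isolated), via cyclic hemiketal 10 (not isolated)
Conditions: 1 M HCl, MeOH/THF, 40 °C; evaporate; then PPTS (10 mol%), toluene (0.02 M), 4 Å MS, 80 °C, Ar
Reagents that add atoms: none
Why: Acid transacetalisation of the MOM ethers (methanol traps the formaldehyde unit) followed by hemiketalisation and acid-catalysed cyclodehydration to the cyclic enol ether; the two phenols are equivalent, so only one chromene can form.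

Step 7
Reactants: 11 2-[2,4-bis(triisopropylsilyloxy)phenyl]-7-methoxy-4H-chromen-5-ol
Product: 12 (2S)-2-[2,4-bis(triisopropylsilyloxy)phenyl]-7-methoxy-3,4-dihydro-2H-chromen-5-ol
Conditions: [Ir(cod)(L*)]BArF (2 mol%; L* = phosphinite–oxazoline N,P ligand, antipode that gives 2S), H2 (50 bar), CH2Cl2, rt
Reagents that add atoms: none
Why: Iridium/N,P-catalysed asymmetric hydrogenation of a 2-aryl-4H-chromene (a trisubstituted cyclic enol ether, a known substrate class for these catalysts), where the chiral catalyst delivers H2 to one face of C2=C3 and so sets C2 as S; the first run is checked by chiral HPLC and CD, and the ligand antipode is swapped if the sense is opposite.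

Step 8
Reactants: 12 (2S)-2-[2,4-bis(triisopropylsilyloxy)phenyl]-7-methoxy-3,4-dihydro-2H-chromen-5-ol
Product: 13 (2S)-2-[2,4-bis(triisopropylsilyloxy)phenyl]-7-methoxy-5-[(3-methylbut-2-en-1-yl)oxy]-3,4-dihydro-2H-chromene
Conditions: prenyl bromide (1.3 equiv), K2CO3 (2 equiv), acetone, 50 °C
Reagents that add atoms: 1-bromo-3-methylbut-2-ene (prenyl bromide), CC(C)=CCBr
Why: Williamson O-alkylation of the only free phenol under mild carbonate conditions that leave the aryl silyl ethers and the C2 stereocentre untouched.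

Step 9
Reactants: 13 (2S)-2-[2,4-bis(triisopropylsilyloxy)phenyl]-7-methoxy-5-[(3-methylbut-2-en-1-yl)oxy]-3,4-dihydro-2H-chromene
Product: 17 4-[(2S)-5-hydroxy-7-methoxy-8-(3-methylbut-2-en-1-yl)-3,4-dihydro-2H-chromen-2-yl]benzene-1,3-diol (CNP0115018.1), via ortho-dienone 14 (not isolated), via para-dienone 15 (not isolated), via silylated 8-prenylflavan 16 (not isolated)
Conditions: Eu(fod)3 (10 mol%), PhCl, 90 °C, Ar; then TBAF (2.5 equiv), AcOH (2.5 equiv), THF, 0 °C → rt
Reagents that add atoms: none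
Why: Lewis-acid-catalysed aromatic Claisen rearrangement to C6 followed by Cope rearrangement to C8 (para-Claisen–Cope, restoring the normal prenyl group para to O5) and rearomatisation, then buffered fluoride cleavage of the two aryl silyl ethers; nothing in the sequence touches C2.

**Compound list**

1 | methyl 2,4-dihydroxybenzoate | COC(=O)c1ccc(O)cc1O | starting material
2 | methyl 2,4-bis(triisopropylsilyloxy)benzoate | COC(=O)c1ccc(O[Si](C(C)C)(C(C)C)C(C)C)cc1O[Si](C(C)C)(C(C)C)C(C)C | intermediate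
3 | 1-[2,4-bis(triisopropylsilyloxy)phenyl]cyclopropan-1-ol | OC1(CC1)c1ccc(O[Si](C(C)C)(C(C)C)C(C)C)cc1O[Si](C(C)C)(C(C)C)C(C)C | intermediate
4 | 5-methoxybenzene-1,3-diol (5-methoxyresorcinol) | COc1cc(O)cc(O)c1 | starting material
5 | 1-methoxy-3,5-bis(methoxymethoxy)benzene | COCOc1cc(OC)cc(OCOC)c1 | intermediate
6 | [4-methoxy-2,6-bis(methoxymethoxy)phenyl]lithium | COCOc1cc(OC)cc(OCOC)c1[Li] | intermediate
7 | 2-iodo-5-methoxy-1,3-bis(methoxymethoxy)benzene | COCOc1cc(OC)cc(OCOC)c1I | intermediate
8 | 1-[2,4-bis(triisopropylsilyloxy)phenyl]-3-[4-methoxy-2,6-bis(methoxymethoxy)phenyl]propan-1-one | COCOc1cc(OC)cc(OCOC)c1CCC(=O)c1ccc(O[Si](C(C)C)(C(C)C)C(C)C)cc1O[Si](C(C)C)(C(C)C)C(C)C | intermediate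
9 | 1-[2,4-bis(triisopropylsilyloxy)phenyl]-3-(2,6-dihydroxy-4-methoxyphenyl)propan-1-one | COc1cc(O)c(CCC(=O)c2ccc(O[Si](C(C)C)(C(C)C)C(C)C)cc2O[Si](C(C)C)(C(C)C)C(C)C)c(O)c1 | intermediate
10 | 2-[2,4-bis(triisopropylsilyloxy)phenyl]-7-methoxy-3,4-dihydro-2H-chromene-2,5-diol (cyclic hemiketal, racemic at C2) | COc1cc(O)c2c(c1)OC(O)(c1ccc(O[Si](C(C)C)(C(C)C)C(C)C)cc1O[Si](C(C)C)(C(C)C)C(C)C)CC2 | intermediate
11 | 2-[2,4-bis(triisopropylsilyloxy)phenyl]-7-methoxy-4H-chromen-5-ol | COc1cc(O)c2c(c1)OC(c1ccc(O[Si](C(C)C)(C(C)C)C(C)C)cc1O[Si](C(C)C)(C(C)C)C(C)C)=CC2 | intermediate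
12 | (2S)-2-[2,4-bis(triisopropylsilyloxy)phenyl]-7-methoxy-3,4-dihydro-2H-chromen-5-ol | COc1cc(O)c2c(c1)O[C@H](c1ccc(O[Si](C(C)C)(C(C)C)C(C)C)cc1O[Si](C(C)C)(C(C)C)C(C)C)CC2 | intermediate
13 | (2S)-2-[2,4-bis(triisopropylsilyloxy)phenyl]-7-methoxy-5-[(3-methylbut-2-en-1-yl)oxy]-3,4-dihydro-2H-chromene | COc1cc(OCC=C(C)C)c2c(c1)O[C@H](c1ccc(O[Si](C(C)C)(C(C)C)C(C)C)cc1O[Si](C(C)C)(C(C)C)C(C)C)CC2 | intermediate
14 | (2S)-2-[2,4-bis(triisopropylsilyloxy)phenyl]-7-methoxy-6-(2-methylbut-3-en-2-yl)-3,4-dihydro-2H-chromen-5(6H)-one (both C6 epimers) | COC1=CC(O[C@H](c3ccc(O[Si](C(C)C)(C(C)C)C(C)C)cc3O[Si](C(C)C)(C(C)C)C(C)C)CC2)=C2C(=O)C1C(C)(C)C=C | intermediate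
15 | (2S)-2-[2,4-bis(triisopropylsilyloxy)phenyl]-7-methoxy-8-(3-methylbut-2-en-1-yl)-3,4-dihydro-2H-chromen-5(8H)-one (both C8 epimers) | COC1=CC(=O)C2=C(O[C@H](c3ccc(O[Si](C(C)C)(C(C)C)C(C)C)cc3O[Si](C(C)C)(C(C)C)C(C)C)CC2)C1CC=C(C)C | intermediate
16 | (2S)-2-[2,4-bis(triisopropylsilyloxy)phenyl]-7-methoxy-8-(3-methylbut-2-en-1-yl)-3,4-dihydro-2H-chromen-5-ol | COc1cc(O)c2c(c1CC=C(C)C)O[C@H](c1ccc(O[Si](C(C)C)(C(C)C)C(C)C)cc1O[Si](C(C)C)(C(C)C)C(C)C)CC2 | intermediate
17 | 4-[(2S)-5-hydroxy-7-methoxy-8-(3-methylbut-2-en-1-yl)-3,4-dihydro-2H-chromen-2-yl]benzene-1,3-diol | COc1cc(O)c2c(c1CC=C(C)C)O[C@H](c1ccc(O)cc1O)CC2 | target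

**Step count and risks**

Total steps: 9. Longest linear sequence: 7 steps (1 → 2 → 3 → 8 → 11 → 12 → 13 → 17; the branch 4 → 5 → 7 → 8 is equally long).

Most likely to fail, first: step 5. The iodide is electron-rich and flanked by two alkoxy groups, the palladium homoenolate can lose β-hydride to give the aryl vinyl ketone, and the caesium cyclopropanolate could take a silyl group from the neighbouring ortho oxygen. The fallback sets out from 3 and comes back at 8. Ring-opening iodination of 3 with N-iodosuccinimide (CH2Cl2, 0 °C) gives 3-iodo-1-[2,4-bis(triisopropylsilyloxy)phenyl]propan-1-one F1. Zinc insertion (Zn dust, LiCl, THF, rt) then gives the preformed zinc homoenolate {3-[2,4-bis(triisopropylsilyloxy)phenyl]-3-oxopropyl}zinc iodide F2, which is joined to 7 by Negishi coupling (Pd2(dba)3, SPhos, THF, 50 °C) to give 8. The same bond is made with the same polarity, but by transmetalation of a base-free organozinc instead of β-carbon elimination from an alkoxide.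

Second: step 7, together with the chromene formation in step 6. Chromene 11 is air- and acid-sensitive, and the bulky ortho silyloxy group may slow the hydrogenation or lower the ee. The fallback sets out from 8 and comes back at 12. The MOM groups are removed as in step 6 (1 M HCl, MeOH/THF, rt) but the reaction is stopped at diol ketone 9, which is isolated. Asymmetric transfer hydrogenation (RuCl[(R,R)-TsDPEN](p-cymene), HCO2H/Et3N 5:2, 40 °C) gives (1R)-1-[2,4-bis(triisopropylsilyloxy)phenyl]-3-(2,6-dihydroxy-4-methoxyphenyl)propan-1-ol F3. Mitsunobu cyclisation (PPh3, DIAD, toluene, 0 °C) onto either of the two equivalent phenols then inverts the carbinol centre and gives 12. The weak point of this fallback is partial SN1 leakage at the electron-rich benzylic centre, so it is run cold in a non-polar solvent.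

Third: step 9. The ortho-dienone 14 can tautomerise before the Cope shift and give the 6-(2-methylbut-3-en-2-yl) isomer instead of the 8-prenyl compound. The fallback sets out from 12 and comes back at 16. Bromination para to the free phenol (NBS, 1.0 equiv, CH2Cl2, −78 °C) gives (2S)-8-bromo-2-[2,4-bis(triisopropylsilyloxy)phenyl]-7-methoxy-3,4-dihydro-2H-chromen-5-ol F4. Suzuki–Miyaura coupling with prenylboronic acid pinacol ester (Pd(OAc)2 with a biarylphosphine chosen for linear selectivity, K3PO4, THF/H2O, 40 °C) gives 16, which is desilylated as in the second half of step 9.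

**Further compounds**

F1 | step 5 | 3-iodo-1-[2,4-bis(triisopropylsilyloxy)phenyl]propan-1-one | ICCC(=O)c1ccc(O[Si](C(C)C)(C(C)C)C(C)C)cc1O[Si](C(C)C)(C(C)C)C(C)C
F2 | step 5 | {3-[2,4-bis(triisopropylsilyloxy)phenyl]-3-oxopropyl}zinc iodide | I[Zn]CCC(=O)c1ccc(O[Si](C(C)C)(C(C)C)C(C)C)cc1O[Si](C(C)C)(C(C)C)C(C)C
F3 | step 7 | (1R)-1-[2,4-bis(triisopropylsilyloxy)phenyl]-3-(2,6-dihydroxy-4-methoxyphenyl)propan-1-ol | COc1cc(O)c(CC[C@@H](O)c2ccc(O[Si](C(C)C)(C(C)C)C(C)C)cc2O[Si](C(C)C)(C(C)C)C(C)C)c(O)c1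
F4 | step 9 | (2S)-8-bromo-2-[2,4-bis(triisopropylsilyloxy)phenyl]-7-methoxy-3,4-dihydro-2H-chromen-5-ol | COc1cc(O)c2c(c1Br)O[C@H](c1ccc(O[Si](C(C)C)(C(C)C)C(C)C)cc1O[Si](C(C)C)(C(C)C)C(C)C)CC2
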